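**Assumption:** the SMILES is read as (2R,3S,3aS), with the aryl and methyl groups cis on one face of the five-membered ring and the allyl group on the other face; the propiophenone, 4-methoxyresorcinol and allyltrimethylsilane are taken as catalogue compounds.

**Retrosynthetic overview**
- The C3a–allyl bond is cut last. The target comes from an aromatic cis-(2R,3S)-2-aryl-3-methyl-dihydrobenzofuran-6-ol by oxidative dearomatization: a λ3-iodane turns the phenol para-carbon (normally a nucleophile) into an electrophile, and allylsilane traps it.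
- The cis-dihydrobenzofuranol comes from the flat 2-aryl-3-methylbenzofuran-6-ol; syn asymmetric hydrogenation sets C2 and C3 together.
- The benzofuranol comes from 4-methoxyresorcinol and an α-bromo-propiophenone: C3–C3a by ortho Friedel–Crafts alkylation, O1–C2 by cyclodehydration.
- Ring order: both benzene rings are bought; furan ring (step 2), then its two stereocentres (step 3), then dearomatization of the fused benzene ring to the cyclohexadienone with the quaternary centre (step 4).

**Route**

Step 1
Reactants: 1 1-(3,4,5-trimethoxyphenyl)propan-1-one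
Product: 2 rac-2-bromo-1-(3,4,5-trimethoxyphenyl)propan-1-one
Conditions: CuBr2 (2.1 equiv), EtOAc/CHCl3 1:1, reflux
Reagents that add atoms: copper(II) bromide, Br[Cu]Br
Why: King–Ostrum α-bromination via the enol is selective for the α-CH2 of an aryl ketone whose ring is deactivated by the carbonyl, and the racemic centre does not matter because it becomes sp2 in step 2.

Step 2
Reactants: 2 rac-2-bromo-1-(3,4,5-trimethoxyphenyl)propan-1-one; 3 4-methoxybenzene-1,3-diol (4-methoxyresorcinol)
Product: 5 5-methoxy-3-methyl-2-(3,4,5-trimethoxyphenyl)-1-benzofuran-6-ol, via α-aryl ketone 4 (not isolated)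
Conditions: TiCl4 (1.0 equiv), CF3CH2OH, reflux
Reagents that add atoms: none
Why: Titanium-templated ortho Friedel–Crafts alkylation of the phenol by the α-bromo ketone takes place at C6 of 3 (ortho to OH-1, para to OH-3, the most nucleophilic unhindered carbon) and the o-hydroxyaryl ketone 4 then cyclodehydrates in the same pot, which puts the aryl group at C2 and the methyl at C3, leaves the 6-OH free and carries no stereocentre forward.

Step 3
Reactants: 5 5-methoxy-3-methyl-2-(3,4,5-trimethoxyphenyl)-1-benzofuran-6-ol
Product: 6 (2R,3S)-5-methoxy-3-methyl-2-(3,4,5-trimethoxyphenyl)-2,3-dihydro-1-benzofuran-6-ol (cis)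
Conditions: H2 (60 bar), [Ru(cod)(2-methylallyl)2] (5 mol %), SINpEt·HBF4 (10 mol %, the antipode that gives 2R), KOtBu (10 mol %), toluene, 40 °C
Reagents that add atoms: none
Why: Asymmetric hydrogenation of the furan ring of a benzofuran with a chiral Ru–bis(NHC) catalyst adds both hydrogens to one face of C2=C3, so aryl and methyl are necessarily cis, and the ligand antipode (both are available; the sense is fixed in a pilot run) selects the face that gives 2R,3S while the benzene rings, methyl ethers and phenol stay untouched.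

Step 4
Reactants: 6 (2R,3S)-5-methoxy-3-methyl-2-(3,4,5-trimethoxyphenyl)-2,3-dihydro-1-benzofuran-6-ol; 7 allyltrimethylsilane
Product: 10 (2R,3S,3aS)-5-methoxy-3-methyl-3a-(prop-2-en-1-yl)-2-(3,4,5-trimethoxyphenyl)-3,3a-dihydro-1-benzofuran-6(2H)-one, via aryloxy-λ3-iodane 8 (not isolated), via phenoxonium cation 9 (not isolated)
Conditions: PhI(OAc)2 (1.1 equiv), 7 (5 equiv), (CF3)2CHOH/CH2Cl2 1:1, −20 °C, 10 min; then aq. NaHCO3
Reagents that add atoms: none
Why: In this oxidative dearomative allylation (hypervalent-iodine aromatic-ring umpolung with Hosomi–Sakurai-type trapping) the phenol exchanges onto iodine(III) and ionises in the fluorinated alcohol to a phenoxonium ion whose alkyl-bearing para carbon C3a is the soft electrophilic site, and the allylsilane adds there from the face opposite the cis C3-methyl/C2-aryl pair, which sets 3aS and gives the cross-conjugated dienone after desilylation.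

**Compound list**

1 | 1-(3,4,5-trimethoxyphenyl)propan-1-one (3',4',5'-trimethoxypropiophenone) | CCC(=O)c1cc(OC)c(OC)c(OC)c1 | starting material
2 | rac-2-bromo-1-(3,4,5-trimethoxyphenyl)propan-1-one | CC(Br)C(=O)c1cc(OC)c(OC)c(OC)c1 | intermediate
3 | 4-methoxybenzene-1,3-diol (4-methoxyresorcinol) | COc1ccc(O)cc1O | starting material
4 | rac-2-(2,4-dihydroxy-5-methoxyphenyl)-1-(3,4,5-trimethoxyphenyl)propan-1-one | COc1cc(C(C)C(=O)c2cc(OC)c(OC)c(OC)c2)c(O)cc1O | intermediate
5 | 5-methoxy-3-methyl-2-(3,4,5-trimethoxyphenyl)-1-benzofuran-6-ol | COc1cc2c(C)c(-c3cc(OC)c(OC)c(OC)c3)oc2cc1O | intermediate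
6 | (2R,3S)-5-methoxy-3-methyl-2-(3,4,5-trimethoxyphenyl)-2,3-dihydro-1-benzofuran-6-ol | COc1cc2c(cc1O)O[C@@H](c1cc(OC)c(OC)c(OC)c1)[C@H]2C | intermediate
7 | allyltrimethylsilane | C=CC[Si](C)(C)C | starting material
8 | acetoxy{[(2R,3S)-5-methoxy-3-methyl-2-(3,4,5-trimethoxyphenyl)-2,3-dihydro-1-benzofuran-6-yl]oxy}(phenyl)-λ3-iodane | COc1cc2c(cc1OI(OC(C)=O)c1ccccc1)O[C@@H](c1cc(OC)c(OC)c(OC)c1)[C@H]2C | intermediate
9 | (2R,3S)-phenoxonium cation of 6, drawn as its 5-methyloxonium form (6-oxo, C4=C3a and C7=C7a double bonds, electrophilic at C3a) | C[O+]=C1C=C2C(=CC1=O)O[C@@H](c1cc(OC)c(OC)c(OC)c1)[C@H]2C | intermediate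
10 | (2R,3S,3aS)-5-methoxy-3-methyl-3a-(prop-2-en-1-yl)-2-(3,4,5-trimethoxyphenyl)-3,3a-dihydro-1-benzofuran-6(2H)-one | C=CC[C@]12C=C(OC)C(=O)C=C1O[C@@H](c1cc(OC)c(OC)c(OC)c1)[C@H]2C | target

**Step count**
Total steps: 4. Longest linear sequence: 4 (1 → 2 → 5 → 6 → 10).

**Three steps most likely to fail**

Step 4 (highest risk). The precedent is para-allylation of simple 4-alkylphenols; this substrate adds three risks:
- The allylsilane may attack the methoxy-bearing ortho carbon C5 or the free ortho carbon C7 instead of C3a.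
- Cation 9 may lose the benzylic C3–H and re-aromatize to benzofuran 5.
- The acid-labile benzylic C2–O bond may ionize and epimerize C2.

Fallback, setting out from 6 and returning at 10: separate the oxidation from the C–C bond formation. Compound 6 is oxidised with PhI(OAc)2 in MeOH at 0 °C to the masked o-benzoquinone (2R,3S)-5,5-dimethoxy-3-methyl-2-(3,4,5-trimethoxyphenyl)-2,3-dihydro-1-benzofuran-6(5H)-one F1. The crude ketal is taken up in CH2Cl2 with 7 and ionised with catalytic TMSOTf at −78 °C. Cation 9 then forms with no oxidant, acetate or protic solvent present, and vinylogous Sakurai attack at C3a, again anti to the C3 methyl, gives 10.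

Step 3. A 2-aryl-3-methylbenzofuran (tetrasubstituted C2=C3) is at the edge of the known scope of benzofuran hydrogenation. The free phenol may slow the catalyst, and the sense of induction has to be established experimentally.

Fallback, setting out from 5 and returning at 6: resolution in place of asymmetric catalysis. Compound 5 is hydrogenated over Pd/C (H2 1–4 bar, EtOAc, stopped at one equivalent to avoid benzylic C–O hydrogenolysis). Syn addition gives the racemic cis compound, a 1:1 mixture of 6 and its mirror image (2S,3R)-5-methoxy-3-methyl-2-(3,4,5-trimethoxyphenyl)-2,3-dihydro-1-benzofuran-6-ol F2. Preparative chiral SFC on a polysaccharide phase delivers 6.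

Step 2. O-alkylation of either hydroxyl may compete with C-alkylation and would lead to the 3-aryl-2-methyl regioisomer. The bromide is secondary, and the aryl ketone is sluggish in the cyclodehydration.

Fallback, setting out from 3 and returning at 5: the regiochemistry is fixed by a ketone–ester McMurry closure.
- Compound 3 is C-acetylated at the same C6 position (AcOH, BF3·OEt2, 90 °C) to 1-(2,4-dihydroxy-5-methoxyphenyl)ethan-1-one F3.
- Both hydroxyls are aroylated with 3,4,5-trimethoxybenzoyl chloride (Et3N, DMAP, CH2Cl2) to 4-acetyl-6-methoxy-1,3-phenylene bis(3,4,5-trimethoxybenzoate) F4.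
- Fürstner intramolecular keto-ester coupling (TiCl3, Zn, THF, reflux, high dilution) joins the ketone carbon to the ortho ester carbonyl and gives 5-methoxy-3-methyl-2-(3,4,5-trimethoxyphenyl)-1-benzofuran-6-yl 3,4,5-trimethoxybenzoate F5.
- K2CO3 in MeOH removes the remaining ester and gives 5.

**Further compounds**

F1 | step 4 | (2R,3S)-5,5-dimethoxy-3-methyl-2-(3,4,5-trimethoxyphenyl)-2,3-dihydro-1-benzofuran-6(5H)-one | COC1(OC)C=C2C(=CC1=O)O[C@@H](c1cc(OC)c(OC)c(OC)c1)[C@H]2C
F2 | step 3 | (2S,3R)-5-methoxy-3-methyl-2-(3,4,5-trimethoxyphenyl)-2,3-dihydro-1-benzofuran-6-ol | COc1cc2c(cc1O)O[C@H](c1cc(OC)c(OC)c(OC)c1)[C@@H]2C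
F3 | step 2 | 1-(2,4-dihydroxy-5-methoxyphenyl)ethan-1-one | CC(=O)c1cc(OC)c(O)cc1O
F4 | step 2 | 4-acetyl-6-methoxy-1,3-phenylene bis(3,4,5-trimethoxybenzoate) | CC(=O)c1cc(OC)c(OC(=O)c2cc(OC)c(OC)c(OC)c2)cc1OC(=O)c1cc(OC)c(OC)c(OC)c1
F5 | step 2 | 5-methoxy-3-methyl-2-(3,4,5-trimethoxyphenyl)-1-benzofuran-6-yl 3,4,5-trimethoxybenzoate | COc1cc2c(C)c(-c3cc(OC)c(OC)c(OC)c3)oc2cc1OC(=O)c1cc(OC)c(OC)c(OC)c1
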